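Read at 10.0 d, Thursday's run gives the shape I need for spring, a flask with the same charge of coupling partner (0.170 M) and a little less starting material.

| flask | starting material | coupling partner | capture agent | remark | time |
|---|---|---|---|---|---|
| Monday's | 0.17 M | 0.068 M | 8.5 mM | run made earlier |  |
| Friday's | 0.17 M | 0.10 M | 8.5 mM | run made earlier |  |
| Saturday's | 0.17 M | 0.15 M | 8.5 mM | run made earlier |  |
| Thursday's | 0.19 M | 0.17 M | 8.5 mM | run made earlier |  |
| spring | 0.17 M | 0.170 M | 8.50 mM |  | 20 d |
| noon | 0.12 M | 0.0600 M | 8.50 mM |  | 20 d |

| run | time / d | target / % |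
|---|---|---|
| Monday's | 2.08 | 4.0 |
| Monday's | 4.00 | 3.9 |
| Monday's | 6.00 | 7.3 |
| Monday's | 8.00 | 4.8 |
| Monday's | 10.0 | 8.3 |
| Friday's | 0.833 | 0 |
| Friday's | 1.67 | 4.3 |
| Friday's | 3.00 | 6.8 |
| Friday's | 5.00 | 10.8 |
| Friday's | 10.0 | 15.2 |
| Saturday's | 2.08 | 8.3 |
| Saturday's | 4.00 | 17.6 |
| Saturday's | 6.00 | 20.0 |
| Saturday's | 8.00 | 23.0 |
| Saturday's | 10.0 | 24.0 |
| Thursday's | 0.833 | 2.4 |
| Thursday's | 1.67 | 7.2 |
| Thursday's | 3.00 | 14.4 |
| Thursday's | 5.00 | 20.2 |
| Thursday's | 10.0 | 24.8 |

(readings scatter by 1 percentage point)

- candidate steps: starting material + coupling partner <-> intermediate A; starting material + coupling partner -> intermediate B; intermediate B <-> intermediate C; coupling partner + intermediate C -> side product; coupling partner + intermediate B -> intermediate D; intermediate D -> target; target -> over-reaction product; capture agent + intermediate A -> trapped intermediate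

1. which of the two ends with the higher amount of target, in percent of the starting material charged ("neither" if they lie within 2 percentage points) (spring / noon / neither)
2. target at the end, in percent of the starting material charged, spring
3. target at the end, in percent of the starting material charged, noon

Thursday's curve starts nearly flat, with 2.4% of target at 0.833 d. Between 1.67 d and 3.00 d it climbs at 0.0103 M d⁻¹, while between 5.00 d and 10.0 d it gains 0.00175 M d⁻¹, a much gentler slope. Extending these two straight lines until they cross puts the knee at 3.88 d.

For the level beyond the knee I use the return, meaning the target formed per coupling partner charged, both in moles, at the last reading. Thursday reads 0.277, Saturday 0.272, Friday 0.258 and Monday 0.207, so the return falls at low loading and flattens at high loading. I assume that it holds to the end, and on that assumption I reckon spring at 27.7%. For noon, whose charge of coupling partner lies nearest Monday's, I take Monday's return and reckon 10.4%.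

The forecast names spring, with 29% (24% to 35%) for spring, above my figure, and 9% (6% to 13%) for noon, below it, saying “the curves are flattening as coupling partner runs out”.

The flask gives 27.5% for spring and 9.82% for noon, so spring ends higher.

    starting material + coupling partner ⇌ intermediate A (K = 7.20 M⁻¹, k = 4.20 × 10⁻⁵ M⁻¹ s⁻¹)
    starting material + coupling partner → intermediate B (k = 1.20 × 10⁻⁴ M⁻¹ s⁻¹)
    intermediate B ⇌ intermediate C (K = 1.00, k = 1.50 × 10⁻⁶ s⁻¹)
    coupling partner + intermediate C → side product (k = 1.20 × 10⁻⁴ M⁻¹ s⁻¹)
    coupling partner + intermediate B → intermediate D (k = 3.80 × 10⁻⁴ M⁻¹ s⁻¹)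
    intermediate D → target (k = 2.70 × 10⁻⁶ s⁻¹)
    target → over-reaction product (k = 2.60 × 10⁻⁷ s⁻¹)
    capture agent + intermediate A → trapped intermediate (k = 4.50 × 10⁻⁴ M⁻¹ s⁻¹)

These results correspond to returns of 0.275 for spring and 0.196 for noon. In noon the coupling partner, the limiting reagent, stands at 0% of its charge at 20.0 d, and noon's 9.82% of target is held down by this wearing away of coupling partner: in the same run with the wearing away taken away, the coupling partner kept at its charge, the target stands at 64.1%. For the spring recipe with 0.43 M of coupling partner, Thursday's return predicts 70.1%, and that flask gives 66.1%.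

(The earlier runs and the new flask stem from a simulated flask for an exercise.)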